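**Strategy.** Miyabenol A is grown from its 3,5-dihydroxyphenyl end in three identical cycles, each fusing one trans-2,3-diaryl-2,3-dihydrobenzofuran onto a resorcinol ring. Everything rests on disconnecting the O1–C2 bond of each furan ring to a six-membered chroman-2-ol that carries one extra carbon between O1 and C2. The key step excises this carbon: Baeyer–Villiger migration of C2, which bears the 4-oxygenated aryl group, then ionisation and capture of the C2 cation by the phenol oxygen O1 of the fused resorcinol ring contract lactol to dihydrofuran, the C3 diarylmethine centre steering C2 trans. The lactol arises from amine-catalysed addition of (4-methoxyphenyl)acetaldehyde to an o-quinone methide, which sets C3.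

Key step: step 5

Remark: the sense of induction of the diarylprolinol silyl ether is assigned by analogy with its enamine additions to nitroalkenes; should compound 11 prove enantiomeric, the two catalyst enantiomers are exchanged in steps 4, 7 and 10. Only C4 of each lactol has to be controlled, because its C3 passes through a planar benzylic cation in the following step. The anomeric centre of each lactol and the carbinol centre of each benzhydrol are left undefined because the following step erases them.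

Step 1
Reactants: 1 2-bromo-4,6-dimethoxybenzaldehyde
Product: 2 2-bromo-6-hydroxy-4-methoxybenzaldehyde
Conditions: BCl3, CH2Cl2, −78 → 0 °C; H2O
Reagents that add atoms: none
Why: BCl3 chelates the formyl oxygen and the ortho methoxy group, so this Lewis-acid ether cleavage should remove only the methyl ether ortho to the aldehyde and leave the para one.

Step 2
Reactants: 2 2-bromo-6-hydroxy-4-methoxybenzaldehyde
Product: 3 sodium 3-bromo-2-formyl-5-methoxyphenolate
Conditions: NaH (1.0 equiv), THF, 0 °C → rt; solvent removed, solid dried in vacuo and stored under argon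
Reagents that add atoms: sodium hydride [NaH]
Why: Irreversible acid–base reaction of the chelated phenol with NaH should give the salicylaldehyde sodium salt as an isolable solid, so that one batch serves all three chain-extension steps and no phenolic proton meets an aryllithium.

Step 3
Reactants: 4 1-bromo-3,5-dimethoxybenzene; 3 sodium 3-bromo-2-formyl-5-methoxyphenolate
Product: 6 (2-bromo-6-hydroxy-4-methoxyphenyl)(3,5-dimethoxyphenyl)methanol (racemic), via 3,5-dimethoxyphenyllithium 5 (not isolated)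
Conditions: 4, n-BuLi, THF, −78 °C; then 3 (suspension in THF), −78 → −20 °C; aq NH4Cl
Reagents that add atoms: none
Why: Bromine–lithium exchange followed by 1,2-addition of the aryllithium to the aldehyde of the preformed phenolate, so that one equivalent of organolithium suffices; the carbinol centre is formed without control because step 4 erases it.

Step 4
Reactants: 6 (2-bromo-6-hydroxy-4-methoxyphenyl)(3,5-dimethoxyphenyl)methanol; 7 (4-methoxyphenyl)acetaldehyde
Product: 9 (3R,4R)-5-bromo-4-(3,5-dimethoxyphenyl)-7-methoxy-3-(4-methoxyphenyl)chroman-2-ol (both anomers), via o-quinone methide 8 (not isolated)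
Conditions: (R)-2-[diphenyl(trimethylsilyloxy)methyl]pyrrolidine (20 mol %), PhCO2H (20 mol %), CHCl3, rt
Reagents that add atoms: none
Why: Benzoic acid should dehydrate the electron-rich o-hydroxybenzhydrol to o-quinone methide 8, the (E)-enamine of 7 adds to its methide carbon (enamine-catalysed Michael addition) and the phenol closes the hemiacetal (formal [4+2] annulation); the catalyst shields one enamine face and the synclinal transition state should relay this to the methide carbon, giving the trans-(3R,4R) lactol whose C4 becomes C3 of the dihydrobenzofuran.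

Step 5
Reactants: 9 (3R,4R)-5-bromo-4-(3,5-dimethoxyphenyl)-7-methoxy-3-(4-methoxyphenyl)chroman-2-ol
Product: 11 (2R,3R)-4-bromo-3-(3,5-dimethoxyphenyl)-6-methoxy-2-(4-methoxyphenyl)-2,3-dihydro-1-benzofuran, via formate 10 (not isolated)
Conditions: mCPBA, CH2Cl2, 0 °C → rt; Me2S; then TFA, 0 °C → rt
Reagents that add atoms: none
Why: mCPBA adds to the lactol carbon through the open hydroxy-aldehyde tautomer and the Criegee adduct rearranges with migration of the electron-rich secondary benzylic carbon (retention) to give formate 10, in which the former lactol carbon already lies outside the chain; TFA then ionises this 4-methoxybenzylic formate to a quinoid cation that the freed phenol oxygen captures. The closest known reaction types are the Baeyer–Villiger oxidation of α-aryl aldehydes to benzylic formates and the acid-mediated cycloetherification of o-hydroxyaryl carbinols, telescoped here into a net six-to-five ring contraction that expels the lactol carbon as formic acid. The dihydrofuran ring closes in the 5-exo-trig mode (phenol oxygen onto the exocyclic benzylic cation). The C3 stereocentre (lactol C4) is not touched and is carried over from step 4, and the new C2 centre is set under its control, the two aryl groups settling trans kinetically and, since ionisation is reversible in TFA, thermodynamically. The step needs carbon rather than hydride migration in the Criegee adduct and ring closure rather than elimination of the cation, both of which the 4-methoxyphenyl group on the migrating carbon should secure; the aryl bromide and the methyl ethers are inert.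

Step 6
Reactants: 11 (2R,3R)-4-bromo-3-(3,5-dimethoxyphenyl)-6-methoxy-2-(4-methoxyphenyl)-2,3-dihydro-1-benzofuran; 3 sodium 3-bromo-2-formyl-5-methoxyphenolate
Product: 13 (2-bromo-6-hydroxy-4-methoxyphenyl)[(2R,3R)-3-(3,5-dimethoxyphenyl)-6-methoxy-2-(4-methoxyphenyl)-2,3-dihydro-1-benzofuran-4-yl]methanol (both carbinol epimers), via aryllithium 12 (not isolated)
Conditions: 11, n-BuLi, THF, −78 °C; then 3 (suspension in THF), −78 → −20 °C; aq NH4Cl
Reagents that add atoms: none
Why: Bromine–lithium exchange at −78 °C is faster than deprotonation at the benzylic ether positions of 11, and the aryllithium undergoes 1,2-addition to the aldehyde of 3 to give the benzhydrol as an inconsequential mixture of carbinol epimers.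

Step 7
Reactants: 13 benzhydrol from step 6; 7 (4-methoxyphenyl)acetaldehyde
Product: 15 (3S,4S)-5-bromo-4-[(2R,3R)-3-(3,5-dimethoxyphenyl)-6-methoxy-2-(4-methoxyphenyl)-2,3-dihydro-1-benzofuran-4-yl]-7-methoxy-3-(4-methoxyphenyl)chroman-2-ol (both anomers), via o-quinone methide 14 (not isolated)
Conditions: (S)-2-[diphenyl(trimethylsilyloxy)methyl]pyrrolidine (20 mol %), PhCO2H (20 mol %), CHCl3, rt
Reagents that add atoms: none
Why: Same enamine-catalysed Michael addition and hemiacetalisation as step 4, run with the enantiomeric catalyst so that reagent control should set the (4S) centre needed for the second furan ring against the more distant stereocentres of the first.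

Step 8
Reactants: 15 lactol from step 7
Product: 17 (2S,3S)-4-bromo-3-[(2R,3R)-3-(3,5-dimethoxyphenyl)-6-methoxy-2-(4-methoxyphenyl)-2,3-dihydro-1-benzofuran-4-yl]-6-methoxy-2-(4-methoxyphenyl)-2,3-dihydro-1-benzofuran, via formate 16 (not isolated)
Conditions: mCPBA, CH2Cl2, 0 °C → rt; Me2S; then TFA, 0 °C → rt
Reagents that add atoms: none
Why: Same Baeyer–Villiger oxidation and acid-mediated 5-exo-trig cycloetherification as step 5; the (4S) lactol centre becomes C3 of the new ring and directs the new C2 centre trans, and the existing dihydrobenzofuran, should it ionise in TFA, recloses to its trans form.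

Step 9
Reactants: 17 bis(dihydrobenzofuran) bromide from step 8; 3 sodium 3-bromo-2-formyl-5-methoxyphenolate
Product: 19 (2-bromo-6-hydroxy-4-methoxyphenyl){(2S,3S)-3-[(2R,3R)-3-(3,5-dimethoxyphenyl)-6-methoxy-2-(4-methoxyphenyl)-2,3-dihydro-1-benzofuran-4-yl]-6-methoxy-2-(4-methoxyphenyl)-2,3-dihydro-1-benzofuran-4-yl}methanol (both carbinol epimers), via aryllithium 18 (not isolated)
Conditions: 17, n-BuLi, THF, −78 °C; then 3 (suspension in THF), −78 → −20 °C; aq NH4Cl
Reagents that add atoms: none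
Why: Bromine–lithium exchange and 1,2-addition of the aryllithium to the aldehyde as in step 6, the ether and benzylic C–H bonds of 17 being inert at −78 °C.

Step 10
Reactants: 19 benzhydrol from step 9; 7 (4-methoxyphenyl)acetaldehyde
Product: 21 (3R,4R)-5-bromo-7-methoxy-3-(4-methoxyphenyl)chroman-2-ol carrying at C4 the 4-yl group of the (2S,3S),(2R,3R)-bis(dihydrobenzofuran) (both anomers), via o-quinone methide 20 (not isolated)
Conditions: (R)-2-[diphenyl(trimethylsilyloxy)methyl]pyrrolidine (20 mol %), PhCO2H (20 mol %), CHCl3, rt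
Reagents that add atoms: none
Why: Same enamine-catalysed Michael addition and hemiacetalisation as step 4 with the (R) catalyst, reagent control being relied on to set the (4R) centre of the third furan ring.

Step 11
Reactants: 21 lactol from step 10
Product: 23 (2R,3R)-4-bromo-3-{(2S,3S)-3-[(2R,3R)-3-(3,5-dimethoxyphenyl)-6-methoxy-2-(4-methoxyphenyl)-2,3-dihydro-1-benzofuran-4-yl]-6-methoxy-2-(4-methoxyphenyl)-2,3-dihydro-1-benzofuran-4-yl}-6-methoxy-2-(4-methoxyphenyl)-2,3-dihydro-1-benzofuran, via formate 22 (not isolated)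
Conditions: mCPBA, CH2Cl2, 0 °C → rt; Me2S; then TFA, 0 °C → rt
Reagents that add atoms: none
Why: Same Baeyer–Villiger oxidation and acid-mediated 5-exo-trig cycloetherification as step 5, the (4R) lactol centre becoming C3 and directing C2 trans.

Step 12
Reactants: 23 octa-O-methyl tris(dihydrobenzofuran) bromide
Product: 25 octa-O-acetyl tris(dihydrobenzofuran) bromide, via octaphenol 24 (not isolated)
Conditions: BBr3, CH2Cl2, −78 °C → rt; ice–water; then Ac2O, pyridine, DMAP (cat.), rt
Reagents that add atoms: acetic anhydride CC(=O)OC(C)=O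
Why: BBr3 cleaves all eight aryl methyl ethers (Lewis-acid ether cleavage) before the acid-sensitive stilbene is present, reversible ionisation at the three C2 positions can only return the trans rings fixed by the C3 centres, and acetylation in the same flask should give a chromatographable octaacetate.

Step 13
Reactants: 25 octa-O-acetyl tris(dihydrobenzofuran) bromide; 26 4-acetoxystyrene
Product: 27 nona-O-acetylmiyabenol A
Conditions: Pd2(dba)3 (5 mol %), P(t-Bu)3·HBF4 (12 mol %), Cy2NMe, 1,4-dioxane, 90 °C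
Reagents that add atoms: none
Why: Mizoroki–Heck reaction in which the bulky electron-rich phosphine should allow oxidative addition of zerovalent palladium at the ortho-substituted bromide, syn insertion then syn β-hydride elimination give the (E)-stilbene, and the hindered amine base spares the acetates.

Step 14
Reactants: 27 nona-O-acetylmiyabenol A
Product: 28 miyabenol A
Conditions: K2CO3 (cat.), MeOH–THF, 0 °C → rt, argon; Amberlite IR-120 (H+ form)
Reagents that add atoms: none
Why: Base-catalysed transesterification (Zemplén-type methanolysis) should remove the nine aryl acetates under conditions too mild to touch the stilbene or to epimerise the three benzylic ether rings.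

**Compound list**

1 | 2-bromo-4,6-dimethoxybenzaldehyde | COc1cc(Br)c(C=O)c(OC)c1 | starting material
2 | 2-bromo-6-hydroxy-4-methoxybenzaldehyde | COc1cc(O)c(C=O)c(Br)c1 | intermediate
3 | sodium 3-bromo-2-formyl-5-methoxyphenolate | [Na+].[O-]c1cc(OC)cc(Br)c1C=O | intermediate
4 | 1-bromo-3,5-dimethoxybenzene | COc1cc(Br)cc(OC)c1 | starting material
5 | 3,5-dimethoxyphenyllithium (formed in the flask) | [Li]c1cc(OC)cc(OC)c1 | intermediate
6 | (2-bromo-6-hydroxy-4-methoxyphenyl)(3,5-dimethoxyphenyl)methanol, racemic | OC(c1cc(OC)cc(OC)c1)c1c(O)cc(OC)cc1Br | intermediate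
7 | (4-methoxyphenyl)acetaldehyde | O=CCc1ccc(OC)cc1 | starting material
8 | o-quinone methide 3-bromo-2-[(3,5-dimethoxyphenyl)methylidene]-5-methoxycyclohexa-3,5-dien-1-one (formed in the flask) | O=C1C=C(OC)C=C(Br)C1=Cc1cc(OC)cc(OC)c1 | intermediate
9 | (3R,4R)-5-bromo-4-(3,5-dimethoxyphenyl)-7-methoxy-3-(4-methoxyphenyl)chroman-2-ol, both anomers | Brc1cc(OC)cc2c1[C@@H](c1cc(OC)cc(OC)c1)[C@H](c1ccc(OC)cc1)C(O)O2 | intermediate
10 | (1R,2R)-2-(2-bromo-6-hydroxy-4-methoxyphenyl)-2-(3,5-dimethoxyphenyl)-1-(4-methoxyphenyl)ethyl formate (formed in the flask) | Brc1cc(OC)cc(O)c1[C@@H](c1cc(OC)cc(OC)c1)[C@H](c1ccc(OC)cc1)OC=O | intermediate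
11 | (2R,3R)-4-bromo-3-(3,5-dimethoxyphenyl)-6-methoxy-2-(4-methoxyphenyl)-2,3-dihydro-1-benzofuran | Brc1cc(OC)cc2c1[C@@H](c1cc(OC)cc(OC)c1)[C@H](c1ccc(OC)cc1)O2 | intermediate
12 | 4-lithio analogue of 11 (formed in the flask) | [Li]c1cc(OC)cc2c1[C@@H](c1cc(OC)cc(OC)c1)[C@H](c1ccc(OC)cc1)O2 | intermediate
13 | (2-bromo-6-hydroxy-4-methoxyphenyl)[(2R,3R)-3-(3,5-dimethoxyphenyl)-6-methoxy-2-(4-methoxyphenyl)-2,3-dihydro-1-benzofuran-4-yl]methanol, both carbinol epimers | OC(c1c(O)cc(OC)cc1Br)c1cc(OC)cc2c1[C@@H](c1cc(OC)cc(OC)c1)[C@H](c1ccc(OC)cc1)O2 | intermediate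
14 | o-quinone methide from 13: 3-bromo-5-methoxy-2-(arylmethylidene)cyclohexa-3,5-dien-1-one, aryl being the (2R,3R)-dihydrobenzofuran-4-yl group (formed in the flask) | O=C1C=C(OC)C=C(Br)C1=Cc1cc(OC)cc2c1[C@@H](c1cc(OC)cc(OC)c1)[C@H](c1ccc(OC)cc1)O2 | intermediate
15 | (3S,4S)-5-bromo-4-[(2R,3R)-3-(3,5-dimethoxyphenyl)-6-methoxy-2-(4-methoxyphenyl)-2,3-dihydro-1-benzofuran-4-yl]-7-methoxy-3-(4-methoxyphenyl)chroman-2-ol, both anomers | Brc1cc(OC)cc2c1[C@H](c1cc(OC)cc3c1[C@@H](c1cc(OC)cc(OC)c1)[C@H](c1ccc(OC)cc1)O3)[C@@H](c1ccc(OC)cc1)C(O)O2 | intermediate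
16 | (1S,2S)-2-(2-bromo-6-hydroxy-4-methoxyphenyl)-2-[(2R,3R)-dihydrobenzofuran-4-yl]-1-(4-methoxyphenyl)ethyl formate (formed in the flask) | Brc1cc(OC)cc(O)c1[C@H](c1cc(OC)cc2c1[C@@H](c1cc(OC)cc(OC)c1)[C@H](c1ccc(OC)cc1)O2)[C@@H](c1ccc(OC)cc1)OC=O | intermediate
17 | (2S,3S)-4-bromo-3-[(2R,3R)-3-(3,5-dimethoxyphenyl)-6-methoxy-2-(4-methoxyphenyl)-2,3-dihydro-1-benzofuran-4-yl]-6-methoxy-2-(4-methoxyphenyl)-2,3-dihydro-1-benzofuran | Brc1cc(OC)cc2c1[C@H](c1cc(OC)cc3c1[C@@H](c1cc(OC)cc(OC)c1)[C@H](c1ccc(OC)cc1)O3)[C@@H](c1ccc(OC)cc1)O2 | intermediate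
18 | 4-lithio analogue of 17 (formed in the flask) | [Li]c1cc(OC)cc2c1[C@H](c1cc(OC)cc3c1[C@@H](c1cc(OC)cc(OC)c1)[C@H](c1ccc(OC)cc1)O3)[C@@H](c1ccc(OC)cc1)O2 | intermediate
19 | (2-bromo-6-hydroxy-4-methoxyphenyl){(2S,3S)-3-[(2R,3R)-3-(3,5-dimethoxyphenyl)-6-methoxy-2-(4-methoxyphenyl)-2,3-dihydro-1-benzofuran-4-yl]-6-methoxy-2-(4-methoxyphenyl)-2,3-dihydro-1-benzofuran-4-yl}methanol, both carbinol epimers | OC(c1c(O)cc(OC)cc1Br)c1cc(OC)cc2c1[C@H](c1cc(OC)cc3c1[C@@H](c1cc(OC)cc(OC)c1)[C@H](c1ccc(OC)cc1)O3)[C@@H](c1ccc(OC)cc1)O2 | intermediate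
20 | o-quinone methide from 19 (formed in the flask) | O=C1C=C(OC)C=C(Br)C1=Cc1cc(OC)cc2c1[C@H](c1cc(OC)cc3c1[C@@H](c1cc(OC)cc(OC)c1)[C@H](c1ccc(OC)cc1)O3)[C@@H](c1ccc(OC)cc1)O2 | intermediate
21 | (3R,4R)-5-bromo-7-methoxy-3-(4-methoxyphenyl)chroman-2-ol carrying at C4 the (2S,3S),(2R,3R)-bis(dihydrobenzofuran)-4-yl group, both anomers | Brc1cc(OC)cc2c1[C@@H](c1cc(OC)cc3c1[C@H](c1cc(OC)cc4c1[C@@H](c1cc(OC)cc(OC)c1)[C@H](c1ccc(OC)cc1)O4)[C@@H](c1ccc(OC)cc1)O3)[C@H](c1ccc(OC)cc1)C(O)O2 | intermediate
22 | (1R,2R)-2-(2-bromo-6-hydroxy-4-methoxyphenyl)-2-[bis(dihydrobenzofuran)-4-yl]-1-(4-methoxyphenyl)ethyl formate (formed in the flask) | Brc1cc(OC)cc(O)c1[C@@H](c1cc(OC)cc2c1[C@H](c1cc(OC)cc3c1[C@@H](c1cc(OC)cc(OC)c1)[C@H](c1ccc(OC)cc1)O3)[C@@H](c1ccc(OC)cc1)O2)[C@H](c1ccc(OC)cc1)OC=O | intermediate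
23 | (2R,3R)-4-bromo-3-{(2S,3S)-3-[(2R,3R)-3-(3,5-dimethoxyphenyl)-6-methoxy-2-(4-methoxyphenyl)-2,3-dihydro-1-benzofuran-4-yl]-6-methoxy-2-(4-methoxyphenyl)-2,3-dihydro-1-benzofuran-4-yl}-6-methoxy-2-(4-methoxyphenyl)-2,3-dihydro-1-benzofuran | Brc1cc(OC)cc2c1[C@@H](c1cc(OC)cc3c1[C@H](c1cc(OC)cc4c1[C@@H](c1cc(OC)cc(OC)c1)[C@H](c1ccc(OC)cc1)O4)[C@@H](c1ccc(OC)cc1)O3)[C@H](c1ccc(OC)cc1)O2 | intermediate
24 | octaphenol: all eight methyl ethers of 23 replaced by OH (formed in the flask) | Brc1cc(O)cc2c1[C@@H](c1cc(O)cc3c1[C@H](c1cc(O)cc4c1[C@@H](c1cc(O)cc(O)c1)[C@H](c1ccc(O)cc1)O4)[C@@H](c1ccc(O)cc1)O3)[C@H](c1ccc(O)cc1)O2 | intermediate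
25 | octaacetate of 24 | Brc1cc(OC(C)=O)cc2c1[C@@H](c1cc(OC(C)=O)cc3c1[C@H](c1cc(OC(C)=O)cc4c1[C@@H](c1cc(OC(C)=O)cc(OC(C)=O)c1)[C@H](c1ccc(OC(C)=O)cc1)O4)[C@@H](c1ccc(OC(C)=O)cc1)O3)[C@H](c1ccc(OC(C)=O)cc1)O2 | intermediate
26 | 4-acetoxystyrene (4-ethenylphenyl acetate) | C=Cc1ccc(OC(C)=O)cc1 | starting material
27 | nona-O-acetylmiyabenol A, (E)-stilbene | CC(=O)Oc1ccc(/C=C/c2cc(OC(C)=O)cc3c2[C@@H](c2cc(OC(C)=O)cc4c2[C@H](c2cc(OC(C)=O)cc5c2[C@@H](c2cc(OC(C)=O)cc(OC(C)=O)c2)[C@H](c2ccc(OC(C)=O)cc2)O5)[C@@H](c2ccc(OC(C)=O)cc2)O4)[C@H](c2ccc(OC(C)=O)cc2)O3)cc1 | intermediate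
28 | miyabenol A | Oc1ccc(/C=C/c2cc(O)cc3c2[C@@H](c2cc(O)cc4c2[C@H](c2cc(O)cc5c2[C@@H](c2cc(O)cc(O)c2)[C@H](c2ccc(O)cc2)O5)[C@@H](c2ccc(O)cc2)O4)[C@H](c2ccc(O)cc2)O3)cc1 | target

**Step count.** Total: 14 steps. Longest linear sequence: 14 steps (1 → 28).

**Steps most likely to fail**

1. Step 5 (the same holds for its repeats, steps 8 and 11). In the Criegee adduct hydride may migrate instead of the benzylic carbon, so that the lactol is merely oxidised to the dihydrocoumarin. The fallback sets out from 9 and returns at 11. Lactol 9 reacts through its open aldehyde form with MeMgBr (THF, 0 °C) to give (3R,4R)-4-(2-bromo-6-hydroxy-4-methoxyphenyl)-4-(3,5-dimethoxyphenyl)-3-(4-methoxyphenyl)butan-2-ol F1. Oxidation with n-Pr4N[RuO4] and N-methylmorpholine N-oxide gives the corresponding butan-2-one F2, which sits in equilibrium with its six-membered hemiketal. mCPBA then effects the Baeyer–Villiger oxidation of this benzyl methyl ketone, where only the secondary benzylic carbon can compete with methyl, to give the (1R,2R)-benzylic acetate F3. TFA ionises it and closes the ring to 11, so the six-to-five contraction is kept.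

2. Step 10 (and, to a lesser degree, step 7). The crowded o-quinone methide may react sluggishly with the enamine, and facial selectivity may erode where the existing stereocentres oppose the catalyst. The fallback sets out from 19 and returns at 21. Benzhydrol 19 is converted with 4-methylbenzenesulfinic acid (CH2Cl2, rt) into the bench-stable o-quinone methide precursor, the α-tosyl diarylmethane F4. Cs2CO3 releases o-quinone methide 20 in the presence of the ammonium enolate generated from (4-methoxyphenyl)acetic acid, t-BuCOCl, i-Pr2NEt and the isothiourea catalyst (2S,3R)-3-isopropyl-2-phenyl-3,4-dihydro-2H-benzo[4,5]thiazolo[3,2-a]pyrimidine or its enantiomer, whichever delivers the 4R centre. This Michael addition–lactonisation gives the (3R,4R)-dihydrocoumarin F5, whose diastereomeric purity can be raised by crystallisation. i-Bu2AlH (CH2Cl2, −78 °C) reduces it to lactol 21.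

3. Step 13. Oxidative addition at the ortho-substituted bromide may be slow, allowing acetate loss and styrene polymerisation to compete. The fallback sets out from 25 and returns at 27. Stille coupling of 25 with tributyl(vinyl)stannane (Pd(PPh3)4, toluene, 100 °C) gives the 4-ethenyl analogue of 25, F6. The Heck reaction is then run the other way round with 4-iodophenyl acetate, whose unhindered iodide adds readily to zerovalent palladium (Pd(OAc)2, n-Bu4NCl, NaHCO3, DMF, 60 °C), to give 27.

**Further compounds**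

F1 | step 5 | (3R,4R)-4-(2-bromo-6-hydroxy-4-methoxyphenyl)-4-(3,5-dimethoxyphenyl)-3-(4-methoxyphenyl)butan-2-ol, both C2 epimers | Brc1cc(OC)cc(O)c1[C@@H](c1cc(OC)cc(OC)c1)[C@H](c1ccc(OC)cc1)C(C)O
F2 | step 5 | (3R,4R)-4-(2-bromo-6-hydroxy-4-methoxyphenyl)-4-(3,5-dimethoxyphenyl)-3-(4-methoxyphenyl)butan-2-one | Brc1cc(OC)cc(O)c1[C@@H](c1cc(OC)cc(OC)c1)[C@H](c1ccc(OC)cc1)C(C)=O
F3 | step 5 | (1R,2R)-2-(2-bromo-6-hydroxy-4-methoxyphenyl)-2-(3,5-dimethoxyphenyl)-1-(4-methoxyphenyl)ethyl acetate | Brc1cc(OC)cc(O)c1[C@@H](c1cc(OC)cc(OC)c1)[C@H](c1ccc(OC)cc1)OC(C)=O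
F4 | step 10 | 3-bromo-5-methoxy-2-[aryl(4-methylbenzenesulfonyl)methyl]phenol, aryl being the bis(dihydrobenzofuran)-4-yl group of 19 | Cc1ccc(cc1)S(=O)(=O)C(c1c(O)cc(OC)cc1Br)c1cc(OC)cc2c1[C@H](c1cc(OC)cc3c1[C@@H](c1cc(OC)cc(OC)c1)[C@H](c1ccc(OC)cc1)O3)[C@@H](c1ccc(OC)cc1)O2
F5 | step 10 | (3R,4R)-5-bromo-7-methoxy-3-(4-methoxyphenyl)chroman-2-one carrying at C4 the bis(dihydrobenzofuran)-4-yl group | Brc1cc(OC)cc2c1[C@@H](c1cc(OC)cc3c1[C@H](c1cc(OC)cc4c1[C@@H](c1cc(OC)cc(OC)c1)[C@H](c1ccc(OC)cc1)O4)[C@@H](c1ccc(OC)cc1)O3)[C@H](c1ccc(OC)cc1)C(=O)O2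
F6 | step 13 | 4-ethenyl analogue of octaacetate 25 | C=Cc1cc(OC(C)=O)cc2c1[C@@H](c1cc(OC(C)=O)cc3c1[C@H](c1cc(OC(C)=O)cc4c1[C@@H](c1cc(OC(C)=O)cc(OC(C)=O)c1)[C@H](c1ccc(OC(C)=O)cc1)O4)[C@@H](c1ccc(OC(C)=O)cc1)O3)[C@H](c1ccc(OC(C)=O)cc1)O2
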